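- A small charge of partner leaves open intermediate still climbing at the last west reading, 53.8% at 15.0 h, whereas the north-west run has turned over by 15.0 h. We therefore ask what the flask would need for the opposite outcome, a maximum pushed to the time limit.

| flask | starting material | partner | remark | time |
|---|---|---|---|---|
| west | 0.050 M | 0.018 M | run made earlier |  |
| north-west | 0.050 M | 0.070 M | run made earlier |  |
| south-east | 0.025 M | 0.035 M | run made earlier |  |
| flask | 0.050 M | 0.0350 M |  | 20 h |

| run | time / h | open intermediate / % | product / % |
|---|---|---|---|
| west | 3.00 | 29.8 | 0.6 |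
| west | 4.00 | 36.5 | 0.4 |
| west | 5.00 | 40.1 | 0.8 |
| west | 6.00 | 44.6 | 1.9 |
| west | 10.0 | 51.6 | 4.8 |
| west | 12.0 | 53.0 | 6.5 |
| west | 15.0 | 53.8 | 9.3 |
| north-west | 3.00 | 29.2 | 0.8 |
| north-west | 4.00 | 33.8 | 1.8 |
| north-west | 5.00 | 38.3 | 3.8 |
| north-west | 6.00 | 40.6 | 6.6 |
| north-west | 10.0 | 42.2 | 16.8 |
| north-west | 12.0 | 40.8 | 22.5 |
| north-west | 15.0 | 36.4 | 30.9 |
| south-east | 3.00 | 29.6 | 0.9 |
| south-east | 4.00 | 34.9 | 1.3 |
| south-east | 6.00 | 42.7 | 3.5 |
| south-east | 10.0 | 47.2 | 9.4 |
| south-east | 15.0 | 44.2 | 20.3 |

(each reading ± 0.3 percentage points)

- the best time, 20 h at the latest, for open intermediate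
- the amount of open intermediate, in percent of the starting material charged, at that time

- the numbers in the tables scatter by 0.3 percentage points (one standard deviation)
- steps that have been proposed: starting material <-> open intermediate; partner -> second intermediate; open intermediate + second intermediate -> product

- We treat the loss to product as a small correction to a first-order relaxation. The sum of open intermediate and product in the west run gains 30.4% by 3.00 h, then 16.1% over the next equal interval. This gives a relaxation rate λ = 0.212 h⁻¹ and a plateau g = 64.6%.
- Call the leak s the pseudo-first-order loss: product gained per hour per unit of open intermediate, scaled to the flask's partner charge. Between 10.0 h and 15.0 h, the readings of north-west give s = 0.0346 h⁻¹ and those of west 0.0330 h⁻¹.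
- At a maximum, I = g(1 − P)/(1 + s/λ), with I and P the open intermediate and product. South-east was charged with the same partner concentration as the flask, so we borrow P from its reading, 9.4% at 10.0 h, and reckon I = 50.3% for the flask.
- In the flask, we reckon that the remaining supply, λg·exp(−λt), equals the loss sI near 9.73 h. At 20 h the ratio of supply to loss would have to reach one for the opposite outcome, but we reckon it at 0.113.
- The forecast, lower than our reckoned 50.3%, gives 47.8% at 10.5 h, where open intermediate “peaks where its supply equals its loss”.

- The flask gives 48.6% at 11.2 h.

    starting material ⇌ open intermediate (K = 1.70, k = 3.80 × 10⁻⁵ s⁻¹)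
    partner → second intermediate (k = 1.10 × 10⁻⁵ s⁻¹)
    open intermediate + second intermediate → product (k = 0.00130 L mol⁻¹ s⁻¹)

- From 10.0 h to 20.0 h the product of the flask rises by 16 percentage points, and s times the mean of its open intermediate at those two times gives 16 points. Scaled to the 0.060 M of partner in a neighbour flask, otherwise charged alike, s becomes 0.0592 h⁻¹, and multiplying the flask's 24.5% of product in that proportion gives an estimate of 41.9%. That neighbour flask holds 38.7% product at 20.0 h, with open intermediate at 33.9%.

The earlier runs and the new flask come from a simulation from invented constants, and the scatter is random.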